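**Retrosynthetic overview**

1. The C3 formyl group and the C3=C4 bond of target 23 are traced back to the C4 ketone of tetralone 19 (chloroformylation, hydrodechlorination, desilylation).
2. Ring A is a benzene ring with four adjacent substituents (C4a, C8a, C8–OMe, C7–OH), and its C8a–C1 bond lies ortho to the C8 methoxy and meta to the C7 oxygen, where closure onto a preformed arene would not go. Ring A is therefore built rather than substituted: 19 ⇒ dienyl ynone 17 by intramolecular Diels–Alder reaction (C8a–C4a and C6–C5) and dehydrogenation, which closes rings A and B together.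
3. 17 ⇒ γ-lactone 14 (ethynyl Grignard opening, acetylation). The lactone holds C4 at the acid level and the C2 CH2O group, so the ynone appears only after the silyl dienol ether is in place. The diene comes from a vinyl group (ozonolysis, methoxyphosphonate olefination, enol silylation).
4. C1 and C2 are set together by iridium/amine dual-catalysed α-allylation of methyl 4-oxobutanoate with the vanillin-derived aryl vinyl carbinol.
5. Ring order: temporary lactone (step 4), then rings A and B in step 11.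

Key step: step 11

Remarks: locants C1–C8a are those of the dihydronaphthalene core of the target and are used for the same atoms in every intermediate. TBS = tert-butyldimethylsilyl; Ar = 4-(TBSO)-3-methoxyphenyl.

Assumption: the two catalysts of step 3 are taken to act independently, the (R)-amine giving (S) at the formyl-bearing carbon and the (R)-ligand giving (S) at the benzylic carbon; should the ligand induce the opposite sense, its enantiomer is used and nothing else changes.

**Route**

Step 1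
Reactants: 1 vanillin
Product: 2 4-{[tert-butyl(dimethyl)silyl]oxy}-3-methoxybenzaldehyde
Conditions: TBSCl, imidazole, DMF, 0 °C → rt
Reagents that add atoms: tert-butyl(chloro)dimethylsilane (TBSCl), CC(C)(C)[Si](C)(C)Cl
Why: Silylation of a phenol with a silyl chloride and imidazole is general and masks the acidic phenol through the organometallic, acidic and oxidative steps that follow.

Step 2
Reactants: 2 4-(TBSO)-3-methoxybenzaldehyde; 3 vinylmagnesium bromide
Product: 4 rac-1-Ar-prop-2-en-1-ol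
Conditions: THF, −78 → 0 °C; sat aq NH4Cl
Reagents that add atoms: none
Why: Grignard 1,2-addition to an aromatic aldehyde gives the branched allylic alcohol, whose configuration is irrelevant because the carbinol carbon is ionised in step 3.

Step 3
Reactants: 4 rac-1-Ar-prop-2-en-1-ol; 5 methyl 4-oxobutanoate
Product: 6 methyl (3S,4S)-4-Ar-3-formylhex-5-enoate
Conditions: [Ir(cod)Cl]2 (3 mol%), (R)-4-(5H-dibenzo[b,f]azepin-5-yl)dinaphtho[2,1-d:1',2'-f][1,3,2]dioxaphosphepine (12 mol%), (R)-2-{bis[3,5-bis(trifluoromethyl)phenyl][(trimethylsilyl)oxy]methyl}pyrrolidine (15 mol%), (MeO)2P(O)OH (promoter), 5 (2 equiv), ClCH2CH2Cl, 25 °C; product used at once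
Reagents that add atoms: none
Why: In this dual iridium/amine-catalysed stereodivergent α-allylation of a linear aldehyde, the η3-allyl complex of trivalent iridium formed from either enantiomer of 4 is attacked at its benzylic terminus by the enamine of 5, the ligand fixing C1 (S) and the (R)-amine shielding one enamine face to fix C2 (S) independently, so the required diastereomer follows from the pairing of the two catalysts.

Step 4
Reactants: 6 methyl (3S,4S)-4-Ar-3-formylhex-5-enoate
Product: 8 (4S)-4-[(1S)-1-Ar-prop-2-en-1-yl]oxolan-2-one, via hydroxy ester 7 (not isolated)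
Conditions: NaBH4, MeOH, 0 °C; then p-MeC6H4SO3H·H2O (5 mol%), CH2Cl2, rt
Reagents that add atoms: none
Why: NaBH4 reduces the aldehyde but not the methyl ester, and the γ-hydroxy ester closes to the five-membered lactone under acid catalysis, which removes the epimerisable formyl-bearing centre and protects both the future CH2OAc oxygen and the C4 carboxyl carbon in one ring.

Step 5
Reactants: 8 (4S)-4-[(1S)-1-Ar-prop-2-en-1-yl]oxolan-2-one
Product: 10 (2S)-2-Ar-2-[(3S)-5-oxooxolan-3-yl]acetaldehyde, via secondary ozonide 9 (not isolated)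
Conditions: O3, CH2Cl2, −78 °C (Sudan Red 7B as end-point indicator); then PPh3, −78 °C → rt; used crude
Reagents that add atoms: ozone, [O-][O+]=O
Why: Ozonolysis with reductive work-up cleaves the monosubstituted alkene much faster than the silylated aryl ring when ozone is dosed against an indicator, and the neutral PPh3 reduction should not epimerise the new α-aryl aldehyde.

Step 6
Reactants: 11 dimethyl (1-diazo-2-oxopropyl)phosphonate
Product: 12 dimethyl (1-methoxy-2-oxopropyl)phosphonate (racemic)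
Conditions: Rh2(OAc)4 (1 mol%), MeOH (5 equiv), CH2Cl2, 40 °C
Reagents that add atoms: methanol, CO
Why: Rhodium-carbenoid O–H insertion of an α-diazo-β-ketophosphonate into an alcohol is an established route to α-alkoxy phosphonates.

Step 7
Reactants: 10 (2S)-2-Ar-2-[(3S)-5-oxooxolan-3-yl]acetaldehyde; 12 dimethyl (1-methoxy-2-oxopropyl)phosphonate
Product: 13 (4S)-4-[(1R,2Z)-1-Ar-3-methoxy-4-oxopent-2-en-1-yl]oxolan-2-one
Conditions: 12, LiCl, i-Pr2NEt, MeCN, 0 °C, 30 min; then 10, 0 °C → rt
Reagents that add atoms: none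
Why: In this Horner–Wadsworth–Emmons olefination under LiCl/tertiary-amine conditions the lithium-chelated phosphonate anion is preformed so that the α-aryl aldehyde meets no strong free base, and reversible addition should favour the alkene with C1 trans to the acetyl group, which is the (Z)-2-methoxy enone needed for an s-cis diene.

Step 8
Reactants: 13 (4S)-4-[(1R,2Z)-1-Ar-3-methoxy-4-oxopent-2-en-1-yl]oxolan-2-one
Product: 14 (4S)-4-[(1R,2Z)-1-Ar-4-(TBSO)-3-methoxypenta-2,4-dien-1-yl]oxolan-2-one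
Conditions: TBSOTf, Et3N, CH2Cl2, −78 → 0 °C; chromatography on Et3N-deactivated silica
Reagents that add atoms: tert-butyldimethylsilyl trifluoromethanesulfonate (TBSOTf), CC(C)(C)[Si](C)(C)OS(=O)(=O)C(F)(F)F
Why: Soft enolisation with a silyl triflate and a tertiary amine removes a proton from the kinetically accessible methyl group to give the cross-conjugated 2-silyloxy diene, the lactone being far less readily enolised under these conditions.

Step 9
Reactants: 14 (4S)-4-[(1R,2Z)-1-Ar-4-(TBSO)-3-methoxypenta-2,4-dien-1-yl]oxolan-2-one; 15 ethynylmagnesium bromide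
Product: 16 (5S,6R,7Z)-6-Ar-9-(TBSO)-5-(hydroxymethyl)-8-methoxydeca-7,9-dien-1-yn-3-one (may sit in equilibrium with its five-membered lactol)
Conditions: THF, −78 → −40 °C; sat aq NH4Cl at −40 °C; used crude
Reagents that add atoms: none
Why: Alkynyl Grignard reagents add once to γ-lactones at low temperature because the magnesium hemiketal alkoxide does not collapse before the quench, and the silyl enol ether keeps the diene ketone out of reach of the nucleophile.

Step 10
Reactants: 16 (5S,6R,7Z)-6-Ar-9-(TBSO)-5-(hydroxymethyl)-8-methoxydeca-7,9-dien-1-yn-3-one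
Product: 17 [(2S,3R,4Z)-3-Ar-6-(TBSO)-5-methoxy-2-(2-oxobut-3-yn-1-yl)hexa-4,6-dien-1-yl] acetate
Conditions: Ac2O, pyridine, CH2Cl2, 0 °C
Reagents that add atoms: acetic anhydride, CC(=O)OC(C)=O
Why: Acetylation of the primary alcohol with acetic anhydride and pyridine at 0 °C needs no nucleophilic catalyst, and a terminal ynone and a silyl enol ether should both persist under these conditions.

Step 11
Reactants: 17 [(2S,3R,4Z)-3-Ar-6-(TBSO)-5-methoxy-2-(2-oxobut-3-yn-1-yl)hexa-4,6-dien-1-yl] acetate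
Product: 19 [(1S,2S)-1-Ar-7-(TBSO)-8-methoxy-4-oxo-1,2,3,4-tetrahydronaphthalen-2-yl]methyl acetate (trans), via cyclohexadiene cycloadduct 18 (not isolated)
Conditions: PhMe (0.01 M), 2,6-di-tert-butyl-4-methylphenol (trace), 90 °C; then DDQ (slight excess), 0 °C → rt
Reagents that add atoms: none
Why: On heating, the electron-rich 2-methoxy-3-silyloxy diene (C8a=C8–C7=C6) adds in a concerted, normal-electron-demand [4+2] fashion to the tethered ynone (C4a≡C5), and DDQ then removes hydride and a proton from the 1,4-cyclohexadiene 18 to give the benzene ring; the closest known reaction type is the type 1 intramolecular Diels–Alder reaction of deca-7,9-dien-1-yn-3-ones followed by oxidative aromatisation of the adduct. Ring B closes in the fused mode through the four-atom tether C1–C2–C3–C4, C8a bonding to the proximal alkyne carbon C4a so that the C4 carbonyl lies inside the new six-membered ring, and ring A is the cycloaddition ring itself, completed by the C6–C5 bond. The only new stereocentre, C8a of 18, forms without control and is erased on aromatisation, so the step leaves no new stereocentre and has none to control. The selectivity the step needs is regiochemical and is secured twice, by the tether, which allows only the fused orientation, and by the C7 silyloxy group, which makes C6 the nucleophilic diene terminus that pairs with the electrophilic β-carbon C5 of the ynone. The (Z) enol ether geometry holds C1 on the outside of the diene so that the s-cis conformer is reachable, and the neutral medium cannot epimerise C1 or C2, C2 lying β to the ketone with no leaving group on it. With a slight excess of DDQ at 0 °C the bis(enol ether) cyclohexadiene should be oxidised well before the diarylmethine C1–H.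

Step 12
Reactants: 19 [(1S,2S)-1-Ar-7-(TBSO)-8-methoxy-4-oxo-1,2,3,4-tetrahydronaphthalen-2-yl]methyl acetate
Product: 21 [(1S,2R)-1-Ar-7-(TBSO)-4-chloro-3-formyl-8-methoxy-1,2-dihydronaphthalen-2-yl]methyl acetate, via chlorovinyl iminium salt 20 (not isolated)
Conditions: POCl3, DMF, ClCH2CH2Cl, 0 → 60 °C; then H2O, 0 °C → rt
Reagents that add atoms: N,N-dimethylformamide, CN(C)C=O; phosphoryl chloride, O=P(Cl)(Cl)Cl; water, O
Why: In the Vilsmeier–Haack chloroformylation of an α-methylene aryl ketone the enol attacks the chloroiminium ion at C3, the C4 oxygen is then exchanged for chloride and hydrolysis frees the β-chloro enal, a sequence in which neither C1 nor C2 is enolised.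

Step 13
Reactants: 21 [(1S,2R)-1-Ar-7-(TBSO)-4-chloro-3-formyl-8-methoxy-1,2-dihydronaphthalen-2-yl]methyl acetate
Product: 22 [(1S,2R)-1-Ar-7-(TBSO)-3-formyl-8-methoxy-1,2-dihydronaphthalen-2-yl]methyl acetate
Conditions: Pd(PPh3)4 (5 mol%), HCO2H, Et3N, DMF, 60 °C
Reagents that add atoms: none
Why: Zerovalent palladium inserts into the activated C4–Cl bond of the β-chloro enal (a vinylogous acid chloride), and formate exchange, decarboxylation and C–H reductive elimination replace chlorine by hydrogen without reducing the enal or touching the homoallylic acetate.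

Step 14
Reactants: 22 [(1S,2R)-1-Ar-7-(TBSO)-3-formyl-8-methoxy-1,2-dihydronaphthalen-2-yl]methyl acetate
Product: 23 [(1S,2R)-3-formyl-7-hydroxy-1-(4-hydroxy-3-methoxyphenyl)-8-methoxy-1,2-dihydronaphthalen-2-yl]methyl acetate (target)
Conditions: Bu4NF, AcOH (1:1), THF, 0 °C; work-up under argon
Reagents that add atoms: none
Why: Fluoride cleaves both aryl silyl ethers, and the acetic acid buffer keeps the medium near neutral so that the primary acetate, the enal and the oxidation-prone dihydronaphthalene should be left intact.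

**Compound list**

1 | vanillin (4-hydroxy-3-methoxybenzaldehyde) | COc1cc(C=O)ccc1O | starting material
2 | 4-{[tert-butyl(dimethyl)silyl]oxy}-3-methoxybenzaldehyde | COc1cc(C=O)ccc1O[Si](C)(C)C(C)(C)C | intermediate
3 | vinylmagnesium bromide | C=C[Mg]Br | starting material
4 | rac-1-(4-{[tert-butyl(dimethyl)silyl]oxy}-3-methoxyphenyl)prop-2-en-1-ol | COc1cc(C(O)C=C)ccc1O[Si](C)(C)C(C)(C)C | intermediate
5 | methyl 4-oxobutanoate | COC(=O)CCC=O | starting material
6 | methyl (3S,4S)-4-(4-{[tert-butyl(dimethyl)silyl]oxy}-3-methoxyphenyl)-3-formylhex-5-enoate | COc1cc([C@H]([C@@H](C=O)CC(=O)OC)C=C)ccc1O[Si](C)(C)C(C)(C)C | intermediate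
7 | methyl (3S,4S)-4-(4-{[tert-butyl(dimethyl)silyl]oxy}-3-methoxyphenyl)-3-(hydroxymethyl)hex-5-enoate | COc1cc([C@H]([C@@H](CO)CC(=O)OC)C=C)ccc1O[Si](C)(C)C(C)(C)C | intermediate
8 | (4S)-4-[(1S)-1-(4-{[tert-butyl(dimethyl)silyl]oxy}-3-methoxyphenyl)prop-2-en-1-yl]oxolan-2-one | COc1cc([C@H]([C@@H]2CC(=O)OC2)C=C)ccc1O[Si](C)(C)C(C)(C)C | intermediate
9 | (4S)-4-[(S)-(4-{[tert-butyl(dimethyl)silyl]oxy}-3-methoxyphenyl)(1,2,4-trioxolan-3-yl)methyl]oxolan-2-one (secondary ozonide, either configuration at the trioxolane carbon) | COc1cc([C@H]([C@@H]2CC(=O)OC2)C3OCOO3)ccc1O[Si](C)(C)C(C)(C)C | intermediate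
10 | (2S)-2-(4-{[tert-butyl(dimethyl)silyl]oxy}-3-methoxyphenyl)-2-[(3S)-5-oxooxolan-3-yl]acetaldehyde | COc1cc([C@H]([C@@H]2CC(=O)OC2)C=O)ccc1O[Si](C)(C)C(C)(C)C | intermediate
11 | dimethyl (1-diazo-2-oxopropyl)phosphonate | CC(=O)C(=[N+]=[N-])P(=O)(OC)OC | starting material
12 | dimethyl (1-methoxy-2-oxopropyl)phosphonate (racemic) | COC(C(C)=O)P(=O)(OC)OC | intermediate
13 | (4S)-4-[(1R,2Z)-1-(4-{[tert-butyl(dimethyl)silyl]oxy}-3-methoxyphenyl)-3-methoxy-4-oxopent-2-en-1-yl]oxolan-2-one | COc1cc([C@H]([C@@H]2CC(=O)OC2)/C=C(OC)/C(C)=O)ccc1O[Si](C)(C)C(C)(C)C | intermediate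
14 | (4S)-4-[(1R,2Z)-1-(4-{[tert-butyl(dimethyl)silyl]oxy}-3-methoxyphenyl)-4-{[tert-butyl(dimethyl)silyl]oxy}-3-methoxypenta-2,4-dien-1-yl]oxolan-2-one | COc1cc([C@H]([C@@H]2CC(=O)OC2)/C=C(OC)/C(=C)O[Si](C)(C)C(C)(C)C)ccc1O[Si](C)(C)C(C)(C)C | intermediate
15 | ethynylmagnesium bromide | C#C[Mg]Br | starting material
16 | (5S,6R,7Z)-6-(4-{[tert-butyl(dimethyl)silyl]oxy}-3-methoxyphenyl)-9-{[tert-butyl(dimethyl)silyl]oxy}-5-(hydroxymethyl)-8-methoxydeca-7,9-dien-1-yn-3-one | COc1cc([C@H]([C@@H](CO)CC(=O)C#C)/C=C(OC)/C(=C)O[Si](C)(C)C(C)(C)C)ccc1O[Si](C)(C)C(C)(C)C | intermediate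
17 | [(2S,3R,4Z)-3-(4-{[tert-butyl(dimethyl)silyl]oxy}-3-methoxyphenyl)-6-{[tert-butyl(dimethyl)silyl]oxy}-5-methoxy-2-(2-oxobut-3-yn-1-yl)hexa-4,6-dien-1-yl] acetate | COc1cc([C@H]([C@@H](COC(C)=O)CC(=O)C#C)/C=C(OC)/C(=C)O[Si](C)(C)C(C)(C)C)ccc1O[Si](C)(C)C(C)(C)C | intermediate
18 | [(1R,2S)-1-(4-{[tert-butyl(dimethyl)silyl]oxy}-3-methoxyphenyl)-7-{[tert-butyl(dimethyl)silyl]oxy}-8-methoxy-4-oxo-1,2,3,4,6,8a-hexahydronaphthalen-2-yl]methyl acetate (either configuration at C8a) | COc1cc([C@H]2C3C(OC)=C(O[Si](C)(C)C(C)(C)C)CC=C3C(=O)C[C@@H]2COC(C)=O)ccc1O[Si](C)(C)C(C)(C)C | intermediate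
19 | [(1S,2S)-1-(4-{[tert-butyl(dimethyl)silyl]oxy}-3-methoxyphenyl)-7-{[tert-butyl(dimethyl)silyl]oxy}-8-methoxy-4-oxo-1,2,3,4-tetrahydronaphthalen-2-yl]methyl acetate | COc1cc([C@H]2c3c(ccc(O[Si](C)(C)C(C)(C)C)c3OC)C(=O)C[C@@H]2COC(C)=O)ccc1O[Si](C)(C)C(C)(C)C | intermediate
20 | N-{[(3R,4S)-3-(acetoxymethyl)-4-(4-{[tert-butyl(dimethyl)silyl]oxy}-3-methoxyphenyl)-6-{[tert-butyl(dimethyl)silyl]oxy}-1-chloro-5-methoxy-3,4-dihydronaphthalen-2-yl]methylidene}-N-methylmethanaminium dichlorophosphate | COc1cc([C@H]2c3c(ccc(O[Si](C)(C)C(C)(C)C)c3OC)C(Cl)=C(C=[N+](C)C)[C@@H]2COC(C)=O)ccc1O[Si](C)(C)C(C)(C)C.[O-]P(=O)(Cl)Cl | intermediate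
21 | [(1S,2R)-1-(4-{[tert-butyl(dimethyl)silyl]oxy}-3-methoxyphenyl)-7-{[tert-butyl(dimethyl)silyl]oxy}-4-chloro-3-formyl-8-methoxy-1,2-dihydronaphthalen-2-yl]methyl acetate | COc1cc([C@H]2c3c(ccc(O[Si](C)(C)C(C)(C)C)c3OC)C(Cl)=C(C=O)[C@@H]2COC(C)=O)ccc1O[Si](C)(C)C(C)(C)C | intermediate
22 | [(1S,2R)-1-(4-{[tert-butyl(dimethyl)silyl]oxy}-3-methoxyphenyl)-7-{[tert-butyl(dimethyl)silyl]oxy}-3-formyl-8-methoxy-1,2-dihydronaphthalen-2-yl]methyl acetate | COc1cc([C@H]2c3c(ccc(O[Si](C)(C)C(C)(C)C)c3OC)C=C(C=O)[C@@H]2COC(C)=O)ccc1O[Si](C)(C)C(C)(C)C | intermediate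
23 | [(1S,2R)-3-formyl-7-hydroxy-1-(4-hydroxy-3-methoxyphenyl)-8-methoxy-1,2-dihydronaphthalen-2-yl]methyl acetate | COc1cc([C@H]2c3c(ccc(O)c3OC)C=C(C=O)[C@@H]2COC(C)=O)ccc1O | target

**Step count**

Total: 14 steps. Longest linear sequence: 13 steps (1 → 23 through steps 1–5 and 7–14); step 6 is a one-step branch.

**Steps most likely to fail**

Step 11 (key step). The terminal ynone may polymerise or be consumed by adventitious nucleophiles before it cyclises, the silyl dienol ether may be hydrolysed on prolonged heating, and DDQ may go on to oxidise the diarylmethine position. The fallback sets out from 14 and comes back at 19. Lactone 14 is opened with commercial lithium (trimethylsilyl)acetylide solution (THF, −78 °C) to the silyl-capped hydroxy ynone F9, which is acetylated (Ac2O, pyridine) to the silyl ynone acetate F10. Silyl ynones tolerate base and heat better than terminal ones, so F10 can be heated in toluene at 110–130 °C to the C5-silylated cyclohexadiene F11 and dehydrogenated with DDQ to the 5-(trimethylsilyl) tetralone F12. Ipso-protodesilylation at C5, para to the C8 methoxy group, with CF3CO2H in CH2Cl2 then gives tetralone 19.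

Step 7. Enolisation of the α-aryl aldehyde may epimerise C1 before olefination, and the olefination may give the wrong enol ether geometry. The fallback sets out from 10 and comes back at 13. Aldehyde 10 is treated at −78 °C with BF3·OEt2 and the silyl enol ether of methoxyacetone, 1-methoxy-2-[(trimethylsilyl)oxy]prop-1-ene F6 (from methoxyacetone, Me3SiCl, NaI, Et3N, MeCN), in a Mukaiyama aldol addition that uses no base. This gives the β-hydroxy-α-methoxy ketone F7 as a mixture at the two new centres. Mesylation (MeSO2Cl, Et3N) gives the mesylate F8, and elimination with DBU, which removes the proton between the methoxy and acetyl groups, gives enone 13. C1 is no longer α to a carbonyl group by the time base is applied.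

Step 3. The electron-rich carbinol may ionise outside the iridium cycle and erode control at C1, and the product aldehyde may epimerise at C2 through its enamine. The fallback sets out from 2 and comes back at 8, with both centres set by one auxiliary.
- Olefination of 2 with diethylphosphonoacetic acid (LiN(SiMe3)2, THF) gives the cinnamic acid F1.
- Activation with pivaloyl chloride/Et3N and acylation of (S)-4-phenyl-1,3-oxazolidin-2-one (LiCl) gives the enoyl imide F2.
- Conjugate addition of vinylmagnesium bromide 3 with CuBr·SMe2 (THF, −78 → −20 °C), anti to the phenyl group of the chelated imide, gives the (3R)-pentenoyl imide F3 and sets C1.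
- Enolisation with NaN(SiMe3)2 and alkylation with tert-butyl bromoacetate at −78 °C, again anti to the auxiliary substituent, sets C2 in the alkylated imide F4.
- LiBH4 (Et2O, MeOH, 0 °C) removes the auxiliary reductively to give the hydroxy tert-butyl ester F5, which lactonises with p-MeC6H4SO3H·H2O in warm toluene to lactone 8.

**Further compounds**

F1 | step 3 | (2E)-3-(4-{[tert-butyl(dimethyl)silyl]oxy}-3-methoxyphenyl)prop-2-enoic acid | COc1cc(/C=C/C(=O)O)ccc1O[Si](C)(C)C(C)(C)C
F2 | step 3 | (4S)-3-[(2E)-3-(4-{[tert-butyl(dimethyl)silyl]oxy}-3-methoxyphenyl)prop-2-enoyl]-4-phenyl-1,3-oxazolidin-2-one | COc1cc(/C=C/C(=O)N2[C@@H](c3ccccc3)COC2=O)ccc1O[Si](C)(C)C(C)(C)C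
F3 | step 3 | (4S)-3-[(3R)-3-(4-{[tert-butyl(dimethyl)silyl]oxy}-3-methoxyphenyl)pent-4-enoyl]-4-phenyl-1,3-oxazolidin-2-one | COc1cc([C@H](CC(=O)N2[C@@H](c3ccccc3)COC2=O)C=C)ccc1O[Si](C)(C)C(C)(C)C
F4 | step 3 | tert-butyl (3S,4S)-4-(4-{[tert-butyl(dimethyl)silyl]oxy}-3-methoxyphenyl)-3-{[(4S)-2-oxo-4-phenyl-1,3-oxazolidin-3-yl]carbonyl}hex-5-enoate | COc1cc([C@H]([C@@H](C(=O)N2[C@@H](c3ccccc3)COC2=O)CC(=O)OC(C)(C)C)C=C)ccc1O[Si](C)(C)C(C)(C)C
F5 | step 3 | tert-butyl (3S,4S)-4-(4-{[tert-butyl(dimethyl)silyl]oxy}-3-methoxyphenyl)-3-(hydroxymethyl)hex-5-enoate | COc1cc([C@H]([C@@H](CO)CC(=O)OC(C)(C)C)C=C)ccc1O[Si](C)(C)C(C)(C)C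
F6 | step 7 | 1-methoxy-2-[(trimethylsilyl)oxy]prop-1-ene | COC=C(C)O[Si](C)(C)C
F7 | step 7 | (4S)-4-[(1S)-1-(4-{[tert-butyl(dimethyl)silyl]oxy}-3-methoxyphenyl)-2-hydroxy-3-methoxy-4-oxopentyl]oxolan-2-one (mixture at side-chain C2 and C3) | COc1cc([C@H]([C@@H]2CC(=O)OC2)C(O)C(OC)C(C)=O)ccc1O[Si](C)(C)C(C)(C)C
F8 | step 7 | (1S)-1-(4-{[tert-butyl(dimethyl)silyl]oxy}-3-methoxyphenyl)-3-methoxy-4-oxo-1-[(3S)-5-oxooxolan-3-yl]pentan-2-yl methanesulfonate (mixture at C2 and C3) | COc1cc([C@H]([C@@H]2CC(=O)OC2)C(OS(C)(=O)=O)C(OC)C(C)=O)ccc1O[Si](C)(C)C(C)(C)C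
F9 | step 11 | (5S,6R,7Z)-6-(4-{[tert-butyl(dimethyl)silyl]oxy}-3-methoxyphenyl)-9-{[tert-butyl(dimethyl)silyl]oxy}-5-(hydroxymethyl)-8-methoxy-1-(trimethylsilyl)deca-7,9-dien-1-yn-3-one | COc1cc([C@H]([C@@H](CO)CC(=O)C#C[Si](C)(C)C)/C=C(OC)/C(=C)O[Si](C)(C)C(C)(C)C)ccc1O[Si](C)(C)C(C)(C)C
F10 | step 11 | [(2S,3R,4Z)-3-(4-{[tert-butyl(dimethyl)silyl]oxy}-3-methoxyphenyl)-6-{[tert-butyl(dimethyl)silyl]oxy}-5-methoxy-2-[2-oxo-4-(trimethylsilyl)but-3-yn-1-yl]hexa-4,6-dien-1-yl] acetate | COc1cc([C@H]([C@@H](COC(C)=O)CC(=O)C#C[Si](C)(C)C)/C=C(OC)/C(=C)O[Si](C)(C)C(C)(C)C)ccc1O[Si](C)(C)C(C)(C)C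
F11 | step 11 | [(1R,2S)-1-(4-{[tert-butyl(dimethyl)silyl]oxy}-3-methoxyphenyl)-7-{[tert-butyl(dimethyl)silyl]oxy}-8-methoxy-4-oxo-5-(trimethylsilyl)-1,2,3,4,6,8a-hexahydronaphthalen-2-yl]methyl acetate (either configuration at C8a) | COc1cc([C@H]2C3C(OC)=C(O[Si](C)(C)C(C)(C)C)CC([Si](C)(C)C)=C3C(=O)C[C@@H]2COC(C)=O)ccc1O[Si](C)(C)C(C)(C)C
F12 | step 11 | [(1S,2S)-1-(4-{[tert-butyl(dimethyl)silyl]oxy}-3-methoxyphenyl)-7-{[tert-butyl(dimethyl)silyl]oxy}-8-methoxy-4-oxo-5-(trimethylsilyl)-1,2,3,4-tetrahydronaphthalen-2-yl]methyl acetate | COc1cc([C@H]2c3c(c([Si](C)(C)C)cc(O[Si](C)(C)C(C)(C)C)c3OC)C(=O)C[C@@H]2COC(C)=O)ccc1O[Si](C)(C)C(C)(C)C
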